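**Retrosynthetic overview**

1. Locants follow the daucane skeleton. Ring A (cyclopentane) is C-1 (quaternary ring-fusion carbon with CH3), C-2 (CH–OAc), C-3 (CH2), C-4 (C(OH)iPr) and C-5 (ring-fusion CH). Ring B (cycloheptene) is C-1, C-5, C-6 (CH–O-anisoyl), C-7, C-8(CH3)=C-9 and C-10 (CH–OH). β is the face of the C-1 methyl group.
2. End game: the oxygen functions are differentiated last (2-naphthylmethyl ether to 2-OAc, 6-O-anisoyl, 10-OTBS removed). The C-6 carbinol comes from a C-6 ketone by reduction directed by the 4β-OH. Ring B is closed by ring-closing metathesis at C-8=C-9 on a cyclopentane whose C-5 acyl arm and C-1 silyloxyallyl arm are trans.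
3. Key disconnection: ring A by a formal [3+2] cycloaddition that forms C-2–C-3 and C-4–C-5 in one operation, from a 2-alkoxycyclopropyl ketone (cyclopropane C-1/C-2/C-5, ketone C-6) and the silyl enol ether of 3-methylbutan-2-one (C-3, C-4, isopropyl).
4. Enabling feature: the oxygen on C-2 and the oxygen on C-6 (a ketone at that stage, attached to C-5) are 1,4-related across the C-1–C-5 ring-fusion bond. C-2/C-1/C-5 is therefore a donor–acceptor cyclopropane retron (C-2 oxocarbenium, C-5 enolate). The tertiary carbinol C-4, β to both C-2–O and C-6=O, is the carbonyl carbon of isopropyl methyl ketone.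
5. The cyclopropane comes from intramolecular cyclopropanation of the diazoacetate of an enantioenriched bis-allylic enol-ether alcohol (C-10 controls quaternary C-1 through a temporary γ-lactone). Order of ring formation: cyclopropane with lactone, lactone opened, ring A (cyclopropane consumed), ring B.

Key step: step 10

Remark: commercial 3-ethoxy-2-methylacrolein is taken as the E isomer; the lipase in step 3 is assumed to follow the Kazlauskas rule.

**Route**

Step 1
Reactants: 1 (E)-3-ethoxy-2-methylprop-2-enal; 2 naphthalen-2-ylmethanol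
Product: 3 (E)-2-methyl-3-(naphthalen-2-ylmethoxy)prop-2-enal
Conditions: PPTS (cat.), toluene, 90 °C, ethanol distilled off
Reagents that add atoms: none
Why: Acid-catalysed vinylogous transesterification (addition–elimination at the β-carbon of the vinylogous formate) is driven by removal of ethanol and should give the thermodynamically favoured E enol ether.

Step 2
Reactants: 3 (E)-2-methyl-3-(naphthalen-2-ylmethoxy)prop-2-enal
Product: 4 rac-(1E)-2-methyl-1-(naphthalen-2-ylmethoxy)penta-1,4-dien-3-ol
Conditions: vinylmagnesium bromide, THF, −78 °C; pH 7 buffer work-up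
Reagents that add atoms: vinylmagnesium bromide, C=C[Mg]Br
Why: 1,2-Grignard addition to the aldehyde of the vinylogous ester gives the racemic, acid-labile bis-allylic alcohol, hence the buffered work-up.

Step 3
Reactants: 4 rac-(1E)-2-methyl-1-(naphthalen-2-ylmethoxy)penta-1,4-dien-3-ol
Product: 5 (3S,1E)-2-methyl-1-(naphthalen-2-ylmethoxy)penta-1,4-dien-3-ol
Conditions: Amano lipase PS, vinyl acetate, MTBE, 30 °C, run past half conversion; chromatography on Et3N-deactivated silica
Reagents that add atoms: none
Why: Lipase-catalysed kinetic resolution by enantioselective transesterification; by the Kazlauskas rule (medium group vinyl, large group the 2-substituted alkenyl) the R alcohol should be acetylated and the S alcohol recovered.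

Step 4
Reactants: 5 (3S,1E)-2-methyl-1-(naphthalen-2-ylmethoxy)penta-1,4-dien-3-ol
Product: 6 (3S,1E)-2-methyl-1-(naphthalen-2-ylmethoxy)penta-1,4-dien-3-yl 2-diazoacetate
Conditions: 2,5-dioxopyrrolidin-1-yl 2-diazoacetate, Et3N, DMAP (cat.), THF, 0 °C to rt
Reagents that add atoms: 2,5-dioxopyrrolidin-1-yl 2-diazoacetate, O=C(C=[N+]=[N-])ON1C(=O)CCC1=O
Why: Acyl transfer from the N-hydroxysuccinimide ester (diazoacetylation) runs under basic conditions that the enol ether tolerates and does not touch the stereocentre.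

Step 5
Reactants: 6 (3S,1E)-2-methyl-1-(naphthalen-2-ylmethoxy)penta-1,4-dien-3-yl 2-diazoacetate
Product: 7 (1S,4S,5R,6R)-5-methyl-6-(naphthalen-2-ylmethoxy)-4-vinyl-3-oxabicyclo[3.1.0]hexan-2-one (vinyl syn to the cyclopropane carbon C-6, naphthylmethoxy exo and cis to the methyl group)
Conditions: bis(N-tert-butylsalicylaldiminato)copper (divalent copper, 5 mol %), toluene, 100 °C, slow addition of 6
Reagents that add atoms: none
Why: Copper-carbenoid intramolecular cyclopropanation of an allylic diazoacetate, in which the electrophilic carbenoid should add to the electron-rich enol ether rather than the vinyl group; the lactone tether forces cis fusion, the E geometry is transferred (alkoxy cis to methyl), and C-10 sets quaternary C-1 because the carbinol hydrogen, not the vinyl group, eclipses the 2-methyl substituent (minimised A(1,2) strain).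

Step 6
Reactants: 7 bicyclic lactone
Product: 8 N-methoxy-N-methylcyclopropanecarboxamide carrying at C-2 a methyl group and an (S)-1-hydroxyallyl group (cis to the amide) and at C-3 the naphthalen-2-ylmethoxy group (trans to the amide)
Conditions: MeNH(OMe)·HCl, isopropylmagnesium chloride, THF, −20 to 0 °C
Reagents that add atoms: N,O-dimethylhydroxylamine hydrochloride, CNOC.Cl
Why: Aminolysis of the lactone by the chloromagnesium amide (Weinreb amide formation) frees the C-10 hydroxyl without Lewis-acid activation of the donor–acceptor cyclopropane; no stereocentre changes.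

Step 7
Reactants: 8 hydroxy Weinreb amide
Product: 9 the tert-butyldimethylsilyl ether of 8
Conditions: TBSOTf, 2,6-lutidine, CH2Cl2, −78 °C
Reagents that add atoms: tert-butyldimethylsilyl triflate, CC(C)(C)[Si](C)(C)OS(=O)(=O)C(F)(F)F
Why: Fast silylation of the secondary allylic alcohol at low temperature with a hindered base should outrun relactonisation and leave the cyclopropane intact.

Step 8
Reactants: 9 silyl-protected Weinreb amide
Product: 10 1-cyclopropyl-3-methylbut-3-en-1-one carrying on the cyclopropane at C-2 a methyl group and an (S)-1-(tert-butyldimethylsilyloxy)allyl group (cis to the acyl group) and at C-3 the naphthalen-2-ylmethoxy group (trans to the acyl group)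
Conditions: 2-methylallylmagnesium chloride, THF, −78 °C; pH 7 buffer quench at −78 °C
Reagents that add atoms: 2-methylallylmagnesium chloride, CC(=C)C[Mg]Cl
Why: Weinreb ketone synthesis; the chelated tetrahedral intermediate prevents over-addition and the cold buffered quench should release the β,γ-unsaturated ketone without conjugation.

Step 9
Reactants: 11 3-methylbutan-2-one
Product: 12 3-methyl-2-(trimethylsilyloxy)but-1-ene
Conditions: LiN(iPr)2, THF, −78 °C; Me3SiCl
Reagents that add atoms: chlorotrimethylsilane, C[Si](C)(C)Cl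
Why: Kinetic deprotonation of the methyl group and O-silylation give the less substituted silyl enol ether.

Step 10
Reactants: 10 2-alkoxycyclopropyl ketone; 12 3-methyl-2-(trimethylsilyloxy)but-1-ene
Product: 14 cyclopentyl ketone cycloadduct with free tertiary alcohol (2α-naphthylmethoxy; 4β-hydroxy-4α-isopropyl; 5β-acyl; 1β-methyl), via tertiary trimethylsilyl ether 13 (not isolated)
Conditions: SnCl4 (0.3 equiv), 12 (2.5 equiv), CH2Cl2, −78 °C; then 1 M HCl, THF, 0 °C
Reagents that add atoms: none
Why: SnCl4 binds the C-6 ketone and the push–pull C-2–C-5 bond of the cyclopropane (the only bond flanked by the alkoxy donor and the keto acceptor) breaks to a 1,3-zwitterion (C-2 oxocarbenium, C-5 tin enolate); C-3 of 12 adds to C-2 in a Mukaiyama-type step and the resulting C-4 silyloxycarbenium is captured by the C-5 enolate. The closest known reaction type is the Lewis-acid-promoted formal [3+2] cycloaddition of 2-alkoxycyclopropyl ketones and esters with silyl enol ethers. Ring A is closed in the second bond formation by a 5-exo-trig intramolecular Mukaiyama aldol (5-(enolexo)-exo-trig). C-2 should be set by Felkin–Anh attack on the oxocarbenium anti to the bulky silyloxyallyl (C-10) branch of quaternary C-1 and past its methyl group (2α-alkoxy); C-5 and C-4 are set in the ring closure, where the enolate terminus C-6 lies on the methyl side of C-1 and the isopropyl group turns away from C-6, so that the three large groups (C-10 branch, acyl, isopropyl) end all-trans (5β-acyl, 4α-isopropyl, 4β-oxygen), which is also the thermodynamically preferred arrangement; C-1 is untouched. The step needs chemoselectivity for the silyl enol ether over the two unactivated alkenes and no migration of the β,γ-double bond, which the much higher nucleophilicity of 12 (used in excess) and the low temperature without base should secure; the acidic work-up cleaves the tertiary trimethylsilyl ether 13.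

Step 11
Reactants: 14 cyclopentyl ketone cycloadduct
Product: 15 10β-(tert-butyldimethylsilyloxy)-4β-hydroxy-2α-(naphthalen-2-ylmethoxy)dauc-8-en-6-one (1β-methyl, 5α-H)
Conditions: second-generation Grubbs catalyst RuCl2(=CHPh)(PCy3)(SIMes) (10 mol %), CH2Cl2, 40 °C, high dilution
Reagents that add atoms: none
Why: Ring-closing olefin metathesis of the 1,1-disubstituted and the monosubstituted alkene on the trans-disposed arms should form the trisubstituted C-8=C-9 cycloheptene (ring B, trans-fused) with loss of ethylene; no stereocentre is touched.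

Step 12
Reactants: 15 hydroazulenone
Product: 16 10β-(tert-butyldimethylsilyloxy)-2α-(naphthalen-2-ylmethoxy)dauc-8-ene-4β,6α-diol
Conditions: Me4NBH(OAc)3, MeCN/AcOH (1:1), −20 °C
Reagents that add atoms: none
Why: Hydroxyl-directed (Evans–Saksena) reduction; the C-4 alkoxy(diacetoxy)borohydride should deliver hydride intramolecularly to the face of the C-6 carbonyl on which the 4β-oxygen lies, giving the 6α-alcohol (anti to 4-OH, cis to 5α-H).

Step 13
Reactants: 16 4β,6α-diol
Product: 17 the 6α-(4-methoxybenzoate) of 16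
Conditions: 4-methoxybenzoyl chloride, Et3N, DMAP (cat.), CH2Cl2, 0 °C to rt
Reagents that add atoms: 4-methoxybenzoyl chloride, COc1ccc(C(=O)Cl)cc1
Why: DMAP-catalysed acylation of the only secondary alcohol; the tertiary C-4 hydroxyl should not react.

Step 14
Reactants: 17 6α-anisoate
Product: 18 10β-(tert-butyldimethylsilyloxy)-2α,4β-dihydroxydauc-8-en-6α-yl 4-methoxybenzoate
Conditions: DDQ, CH2Cl2/pH 7 phosphate buffer, 0 °C to rt
Reagents that add atoms: none
Why: Oxidative cleavage of the 2-naphthylmethyl ether by DDQ (hydride abstraction, hydrolysis of the oxocarbenium); the silyl ether, the ester and the ring alkene should be inert.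

Step 15
Reactants: 18 2α-alcohol
Product: 19 2α-acetoxy-10β-(tert-butyldimethylsilyloxy)-4β-hydroxydauc-8-en-6α-yl 4-methoxybenzoate
Conditions: Ac2O, pyridine, DMAP (cat.), CH2Cl2, rt
Reagents that add atoms: acetic anhydride, CC(=O)OC(C)=O
Why: Acetylation of the secondary C-2 alcohol; the tertiary alcohol stays free under these mild conditions.

Step 16
Reactants: 19 silyl-protected diester
Product: 20 the target, 2α-acetoxy-4β,10β-dihydroxydauc-8-en-6α-yl 4-methoxybenzoate (1β-methyl, 5α-H)
Conditions: HF·pyridine, pyridine, THF, 0 °C to rt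
Reagents that add atoms: none
Why: Fluoride-mediated desilylation under buffered, non-basic conditions should avoid 1,3-acyl migration between O-2 and O-10.

**Compound list**

1 | (E)-3-ethoxy-2-methylprop-2-enal | CCO/C=C(\C)C=O | starting material
2 | naphthalen-2-ylmethanol | OCc1ccc2ccccc2c1 | starting material
3 | (E)-2-methyl-3-(naphthalen-2-ylmethoxy)prop-2-enal | O=C/C(C)=C/OCc1ccc2ccccc2c1 | intermediate
4 | rac-(1E)-2-methyl-1-(naphthalen-2-ylmethoxy)penta-1,4-dien-3-ol | C=CC(O)/C(C)=C/OCc1ccc2ccccc2c1 | intermediate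
5 | (3S,1E)-2-methyl-1-(naphthalen-2-ylmethoxy)penta-1,4-dien-3-ol | C=C[C@H](O)/C(C)=C/OCc1ccc2ccccc2c1 | intermediate
6 | (3S,1E)-2-methyl-1-(naphthalen-2-ylmethoxy)penta-1,4-dien-3-yl 2-diazoacetate | C=C[C@H](OC(=O)C=[N+]=[N-])/C(C)=C/OCc1ccc2ccccc2c1 | intermediate
7 | (1S,4S,5R,6R)-5-methyl-6-(naphthalen-2-ylmethoxy)-4-vinyl-3-oxabicyclo[3.1.0]hexan-2-one | O=C1O[C@@H](C=C)[C@@]2(C)[C@H](OCc3ccc4ccccc4c3)[C@@H]12 | intermediate
8 | hydroxy Weinreb amide (cyclopropane: 2-methyl, 2-[(S)-1-hydroxyallyl] cis to amide, 3-naphthylmethoxy trans to amide) | CON(C)C(=O)[C@@H]1[C@@H](OCc2ccc3ccccc3c2)[C@]1(C)[C@@H](O)C=C | intermediate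
9 | tert-butyldimethylsilyl ether of 8 | CON(C)C(=O)[C@@H]1[C@@H](OCc2ccc3ccccc3c2)[C@]1(C)[C@@H](O[Si](C)(C)C(C)(C)C)C=C | intermediate
10 | 2-alkoxycyclopropyl 2-methylallyl ketone | C=C(C)CC(=O)[C@@H]1[C@@H](OCc2ccc3ccccc3c2)[C@]1(C)[C@@H](O[Si](C)(C)C(C)(C)C)C=C | intermediate
11 | 3-methylbutan-2-one | CC(=O)C(C)C | starting material
12 | 3-methyl-2-(trimethylsilyloxy)but-1-ene | C=C(O[Si](C)(C)C)C(C)C | intermediate
13 | tertiary trimethylsilyl ether of cycloadduct 14 | C=C(C)CC(=O)[C@H]1[C@](O[Si](C)(C)C)(C(C)C)C[C@H](OCc2ccc3ccccc3c2)[C@]1(C)[C@@H](O[Si](C)(C)C(C)(C)C)C=C | intermediate (not isolated)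
14 | cyclopentyl ketone cycloadduct (1β-methyl, 1α-[(S)-1-silyloxyallyl], 2α-naphthylmethoxy, 4β-hydroxy, 4α-isopropyl, 5β-(3-methylbut-3-enoyl)) | C=C(C)CC(=O)[C@H]1[C@](O)(C(C)C)C[C@H](OCc2ccc3ccccc3c2)[C@]1(C)[C@@H](O[Si](C)(C)C(C)(C)C)C=C | intermediate
15 | 10β-(tert-butyldimethylsilyloxy)-4β-hydroxy-2α-(naphthalen-2-ylmethoxy)dauc-8-en-6-one | O=C1CC(C)=C[C@H](O[Si](C)(C)C(C)(C)C)[C@@]2(C)[C@@H](OCc3ccc4ccccc4c3)C[C@@](O)(C(C)C)[C@H]12 | intermediate
16 | 10β-(tert-butyldimethylsilyloxy)-2α-(naphthalen-2-ylmethoxy)dauc-8-ene-4β,6α-diol | O[C@H]1CC(C)=C[C@H](O[Si](C)(C)C(C)(C)C)[C@@]2(C)[C@@H](OCc3ccc4ccccc4c3)C[C@@](O)(C(C)C)[C@H]12 | intermediate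
17 | 6α-(4-methoxybenzoate) of 16 | COc1ccc(C(=O)O[C@H]2CC(C)=C[C@H](O[Si](C)(C)C(C)(C)C)[C@@]3(C)[C@@H](OCc4ccc5ccccc5c4)C[C@@](O)(C(C)C)[C@H]23)cc1 | intermediate
18 | 10β-(tert-butyldimethylsilyloxy)-2α,4β-dihydroxydauc-8-en-6α-yl 4-methoxybenzoate | COc1ccc(C(=O)O[C@H]2CC(C)=C[C@H](O[Si](C)(C)C(C)(C)C)[C@@]3(C)[C@@H](O)C[C@@](O)(C(C)C)[C@H]23)cc1 | intermediate
19 | 2α-acetoxy-10β-(tert-butyldimethylsilyloxy)-4β-hydroxydauc-8-en-6α-yl 4-methoxybenzoate | COc1ccc(C(=O)O[C@H]2CC(C)=C[C@H](O[Si](C)(C)C(C)(C)C)[C@@]3(C)[C@@H](OC(C)=O)C[C@@](O)(C(C)C)[C@H]23)cc1 | intermediate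
20 | 2α-acetoxy-4β,10β-dihydroxydauc-8-en-6α-yl 4-methoxybenzoate | COc1ccc(C(=O)O[C@H]2CC(C)=C[C@H](O)[C@@]3(C)[C@@H](OC(C)=O)C[C@@](O)(C(C)C)[C@H]23)cc1 | target

**Step count**

Total: 16 steps. Longest linear sequence: 15 steps (steps 1 to 8 and 10 to 16; step 9 is a one-step side branch).

**Steps most likely to fail**

Step 10 (key step). The attack of the enol ether on the C-2 oxocarbenium may show poor or reversed facial selectivity, since two large groups on quaternary C-1 compete for the anti position; the C-2 ether would then form mainly as the 2β epimer. The fallback sets out from 10 and 12 and returns at 18. It replaces kinetic control at C-2 by a hydroxyl-directed ketone reduction. The annulation is run as before and the epimer is carried on: 2-epi-cycloadduct F1 is closed by metathesis to 2-epi-hydroazulenone F2, reduced as in step 12 to 2-epi-diol F3, acylated to 2-epi-anisoate F4 and treated with DDQ to give 2β-alcohol F5. Dess–Martin oxidation (NaHCO3, CH2Cl2) then gives 2-ketone F6, and Me4NBH(OAc)3 in MeCN/AcOH should deliver hydride from the face of the 4β-hydroxyl to give the 2α-alcohol 18.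

Step 5. The carbenoid may be delivered to the other face of the enol ether, so that the vinyl group ends anti to the cyclopropane and the C-1/C-10 relationship is wrong. The fallback sets out from 4 and returns at 8. It uses the other enantiomer and resets C-10 by reagent control. The lipase resolution of 4 also gives (R)-acetate F7, which K2CO3 in methanol converts to (R)-alcohol F8. Diazoacetylation as in step 4 gives (R)-diazoacetate F9, and cyclopropanation with the reversed facial sense gives exo-vinyl lactone F10, which has the required configuration at C-1, C-2 and C-5 and differs from 7 only at C-10. Aminolysis as in step 6 gives 10-epi-hydroxy amide F11, Dess–Martin oxidation gives vinyl ketone F12, and reduction with (R)-2-methyl-CBS-oxazaborolidine and catecholborane (toluene, −78 °C) should give 8.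

Step 12. Intramolecular hydride delivery has to pass through a chair with an axial isopropyl group and may lose to external attack on the α face (anti to the C-1 methyl group), which gives the 6β-alcohol. The fallback sets out from 15 and returns at 17. It makes α-face attack the intended event and inverts C-6 during esterification. LiBH(sBu)3 in THF at −78 °C should give 6β-alcohol F13, and Mitsunobu esterification with 4-methoxybenzoic acid, PPh3 and DIAD (toluene, 0 °C to rt) should give 17 with inversion.

**Further compounds**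

F1 | step 10 | 2-epi-cycloadduct (2β-naphthylmethoxy epimer of 14) | C=C(C)CC(=O)[C@H]1[C@](O)(C(C)C)C[C@@H](OCc2ccc3ccccc3c2)[C@]1(C)[C@@H](O[Si](C)(C)C(C)(C)C)C=C
F2 | step 10 | 2-epi-hydroazulenone (2β epimer of 15) | O=C1CC(C)=C[C@H](O[Si](C)(C)C(C)(C)C)[C@@]2(C)[C@H](OCc3ccc4ccccc4c3)C[C@@](O)(C(C)C)[C@H]12
F3 | step 10 | 2-epi-diol (2β epimer of 16) | O[C@H]1CC(C)=C[C@H](O[Si](C)(C)C(C)(C)C)[C@@]2(C)[C@H](OCc3ccc4ccccc4c3)C[C@@](O)(C(C)C)[C@H]12
F4 | step 10 | 2-epi-anisoate (2β epimer of 17) | COc1ccc(C(=O)O[C@H]2CC(C)=C[C@H](O[Si](C)(C)C(C)(C)C)[C@@]3(C)[C@H](OCc4ccc5ccccc5c4)C[C@@](O)(C(C)C)[C@H]23)cc1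
F5 | step 10 | 2β-alcohol (2-epimer of 18) | COc1ccc(C(=O)O[C@H]2CC(C)=C[C@H](O[Si](C)(C)C(C)(C)C)[C@@]3(C)[C@H](O)C[C@@](O)(C(C)C)[C@H]23)cc1
F6 | step 10 | 2-ketone (10β-silyloxy-4β-hydroxy-2-oxodauc-8-en-6α-yl 4-methoxybenzoate) | COc1ccc(C(=O)O[C@H]2CC(C)=C[C@H](O[Si](C)(C)C(C)(C)C)[C@@]3(C)C(=O)C[C@@](O)(C(C)C)[C@H]23)cc1
F7 | step 5 | (3R,1E)-2-methyl-1-(naphthalen-2-ylmethoxy)penta-1,4-dien-3-yl acetate | C=C[C@@H](OC(C)=O)/C(C)=C/OCc1ccc2ccccc2c1
F8 | step 5 | (3R,1E)-2-methyl-1-(naphthalen-2-ylmethoxy)penta-1,4-dien-3-ol | C=C[C@@H](O)/C(C)=C/OCc1ccc2ccccc2c1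
F9 | step 5 | (3R,1E)-2-methyl-1-(naphthalen-2-ylmethoxy)penta-1,4-dien-3-yl 2-diazoacetate | C=C[C@@H](OC(=O)C=[N+]=[N-])/C(C)=C/OCc1ccc2ccccc2c1
F10 | step 5 | exo-vinyl lactone (C-4 epimer of 7, vinyl anti to the cyclopropane) | O=C1O[C@H](C=C)[C@@]2(C)[C@H](OCc3ccc4ccccc4c3)[C@@H]12
F11 | step 5 | 10-epi-hydroxy amide (carbinol epimer of 8) | CON(C)C(=O)[C@@H]1[C@@H](OCc2ccc3ccccc3c2)[C@]1(C)[C@H](O)C=C
F12 | step 5 | vinyl ketone (2-acryloyl cyclopropyl Weinreb amide) | CON(C)C(=O)[C@@H]1[C@@H](OCc2ccc3ccccc3c2)[C@]1(C)C(=O)C=C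
F13 | step 12 | 6β-alcohol (6-epimer of 16) | O[C@@H]1CC(C)=C[C@H](O[Si](C)(C)C(C)(C)C)[C@@]2(C)[C@@H](OCc3ccc4ccccc4c3)C[C@@](O)(C(C)C)[C@H]12
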